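**Retrosynthetic overview**

1. No ring is formed: the benzene ring is bought as methyl 2,4,6-trihydroxybenzoate (1) and only decorated.
2. Ring side: 1 → 4-O-methyl ether 2 → mono-triflate 3, which makes ring carbon C6 an acceptor.
3. Chain side: icosan-1-ol (4) → icosanal (5) → NH2-hydrazone 6, in which the former carbonyl carbon (normally an acceptor) becomes a masked alkyl carbanion.
4. Key disconnection: the ring C6–CH2 bond of target 7 = aryl triflate 3 + hydrazone 6 under nickel catalysis with loss of N2. Two acceptor carbons are joined and the saturated C20 chain arrives at the right oxidation level.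

Assumption: the target has no stereocentre and no stereogenic double bond, so "single enantiomer" is read as the one achiral compound; the side chain is unbranched icosyl (C20).

**Route**

Step 1
Reactants: 1 methyl 2,4,6-trihydroxybenzoate
Product: 2 methyl 2,6-dihydroxy-4-methoxybenzoate
Conditions: Me2SO4 (1.0 equiv), K2CO3 (1.0 equiv), acetone, 0 °C → rt
Reagents that add atoms: dimethyl sulfate, COS(=O)(=O)OC
Why: Williamson-type O-methylation in which the 4-OH, the most acidic phenol and the only one not hydrogen-bonded to the ester, is alkylated first when base and electrophile are limited to one equivalent.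

Step 2
Reactants: 2 methyl 2,6-dihydroxy-4-methoxybenzoate
Product: 3 methyl 2-hydroxy-4-methoxy-6-(trifluoromethylsulfonyloxy)benzoate
Conditions: Tf2O (1.05 equiv), pyridine (3 equiv), CH2Cl2, −40 → 0 °C
Reagents that add atoms: trifluoromethanesulfonic anhydride, O=S(=O)(OS(=O)(=O)C(F)(F)F)C(F)(F)F
Why: Phenol O-triflation in which the two hydroxyls of 2 are equivalent, and the second triflation is slowed because the remaining OH is locked in a hydrogen bond to the ester carbonyl on a ring now deactivated by OTf.

Step 3
Reactants: 4 icosan-1-ol
Product: 5 icosanal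
Conditions: TEMPO (10 mol %), PhI(OAc)2 (1.1 equiv), CH2Cl2, rt
Reagents that add atoms: none
Why: TEMPO/PhI(OAc)2 (oxoammonium) oxidation of a primary alcohol stops at the aldehyde in anhydrous CH2Cl2 without over-oxidation to icosanoic acid.

Step 4
Reactants: 3 methyl 2-hydroxy-4-methoxy-6-(trifluoromethylsulfonyloxy)benzoate; 5 icosanal
Product: 7 methyl 2-hydroxy-6-icosyl-4-methoxybenzoate, via icosanal hydrazone 6 (not isolated)
Conditions: 5 (1.5 equiv), N2H4·H2O (1.6 equiv), THF, rt, 1 h, 4 Å MS; then 3, Ni(cod)2 (10 mol %), PMe3 (40 mol %), K3PO4 (3 equiv), THF, 65 °C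
Reagents that add atoms: none
Why: Proposed new method: zerovalent nickel–PMe3 inserts into the C–OTf bond (ortho to the ester, meta to both oxygen donors), hydrazone 6 binds the arylnickel triflate and is deprotonated by phosphate, the aryl group is transferred to the hydrazone carbon and the diazene-type species loses N2 with protonation at carbon (Wolff–Kishner-type), so the former aldehyde carbon acts as an alkyl carbanion and bonds to the triflate carbon; the closest known reaction type is the nickel-catalysed denitrogenative cross-coupling of aldehyde NH2-hydrazones with aryl halides and aryl sulfonates, stretched here to a long-chain aliphatic hydrazone and a triflate carrying a free chelated ortho-phenol.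

**Compound list**

1 | methyl 2,4,6-trihydroxybenzoate | COC(=O)c1c(O)cc(O)cc1O | starting material
2 | methyl 2,6-dihydroxy-4-methoxybenzoate | COC(=O)c1c(O)cc(OC)cc1O | intermediate
3 | methyl 2-hydroxy-4-methoxy-6-(trifluoromethylsulfonyloxy)benzoate | COC(=O)c1c(O)cc(OC)cc1OS(=O)(=O)C(F)(F)F | intermediate
4 | icosan-1-ol | CCCCCCCCCCCCCCCCCCCCO | starting material
5 | icosanal | CCCCCCCCCCCCCCCCCCCC=O | intermediate
6 | (E)-icosylidenehydrazine (icosanal hydrazone) | CCCCCCCCCCCCCCCCCCC/C=N/N | intermediate (formed in the flask, not isolated)
7 | methyl 2-hydroxy-6-icosyl-4-methoxybenzoate | CCCCCCCCCCCCCCCCCCCCc1cc(OC)cc(O)c1C(=O)OC | target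

**Step count and risk**

Total steps: 4. Longest linear sequence: 3 steps (1 → 2 → 3 → 7); the chain branch is 2 steps (4 → 5 → 7).

Steps most likely to fail, in order:

Step 4. The aliphatic NH2-hydrazone can drift to the azine or undergo plain Wolff–Kishner reduction to icosane. The free chelated phenoxide of 3 may slow oxidative addition or bind nickel, and residual hydrazine may cleave the triflate. The fallback sets out from 5, keeps 3 as the partner, and comes back at 7. Condense 5 with p-toluenesulfonyl hydrazide (MeOH, rt) to icosanal N-tosylhydrazone F1. Couple F1 with 3 using Pd2(dba)3 (2.5 mol %), XPhos (10 mol %), LiOtBu (3.5 equiv), 1,4-dioxane, 100 °C. Here F1 gives the diazoalkane in the flask, the arylpalladium triflate forms a palladium carbene, and the aryl group migrates to the carbene carbon, so the former aldehyde carbon again bonds to the triflate carbon. β-Hydride elimination then gives methyl 2-hydroxy-6-[(E)-icos-1-en-1-yl]-4-methoxybenzoate F2. Hydrogenation of F2 (H2, 10% Pd/C, EtOAc, rt) gives 7.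

Step 1. Statistical over-methylation to the 4,6-dimethyl ether and some attack at O-2/O-6 can cut the yield of 2. The fallback sets out from 1 and comes back at 7. Methylate twice (Me2SO4 2.2 equiv, K2CO3, acetone, reflux); this stops at methyl 2-hydroxy-4,6-dimethoxybenzoate F3 because the last OH is chelated to the ester carbonyl. Triflate F3 (Tf2O, pyridine, CH2Cl2, 0 °C) to methyl 2,4-dimethoxy-6-(trifluoromethylsulfonyloxy)benzoate F4. Couple F4 with hydrazone 6 under the step 4 conditions, now with no free phenol, to methyl 2-icosyl-4,6-dimethoxybenzoate F5. Cleave only the methoxy group ortho to the ester with BCl3 (CH2Cl2, −78 → 0 °C, chelation-directed demethylation) to reach 7.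

Step 2. Bis-triflation, or loss of the triflate on work-up or silica, can erode 3. The fallback sets out from 2 and comes back at 3. Triflate both hydroxyls on purpose (Tf2O 2.5 equiv, pyridine, CH2Cl2, 0 °C → rt) to methyl 4-methoxy-2,6-bis(trifluoromethylsulfonyloxy)benzoate F6. Then remove one triflyl group by S–O cleavage with Et4NOH (2.0 equiv, 1,4-dioxane, rt). The first cleavage leaves a chelated phenoxide whose charge suppresses attack on the second sulfonyl group, so the reaction stops at 3 after mild acid work-up.

**Further compounds**

F1 | step 4 | N'-[(E)-icosylidene]-4-methylbenzenesulfonohydrazide (icosanal N-tosylhydrazone) | CCCCCCCCCCCCCCCCCCC/C=N/NS(=O)(=O)c1ccc(C)cc1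
F2 | step 4 | methyl 2-hydroxy-6-[(E)-icos-1-en-1-yl]-4-methoxybenzoate | CCCCCCCCCCCCCCCCCC/C=C/c1cc(OC)cc(O)c1C(=O)OC
F3 | step 1 | methyl 2-hydroxy-4,6-dimethoxybenzoate | COC(=O)c1c(O)cc(OC)cc1OC
F4 | step 1 | methyl 2,4-dimethoxy-6-(trifluoromethylsulfonyloxy)benzoate | COC(=O)c1c(OC)cc(OC)cc1OS(=O)(=O)C(F)(F)F
F5 | step 1 | methyl 2-icosyl-4,6-dimethoxybenzoate | CCCCCCCCCCCCCCCCCCCCc1cc(OC)cc(OC)c1C(=O)OC
F6 | step 2 | methyl 4-methoxy-2,6-bis(trifluoromethylsulfonyloxy)benzoate | COC(=O)c1c(OS(=O)(=O)C(F)(F)F)cc(OC)cc1OS(=O)(=O)C(F)(F)F
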